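The data stem from a simulated flask with made-up constants; scatter was added.

Something in these flasks is slow, and the earlier run leaves two candidates. First end groups join dissolved second end groups to give links and by-product, while second end groups enter from the held gas, starting from none.

| setting | ash | autumn | summer | winter | noon | midnight |
|---|---|---|---|---|---|---|
| first end groups | 0.56 M | 0.51 M | 0.25 M | 1.5 M | 0.15 M | 2.0 M |
| gas | 120 mM (held) | 120 mM (held) | 120 mM (held) | 120 mM (held) | 120 mM (held) | 120 mM (held) |
| remark | run made earlier |  |  |  |  |  |
| time |  | 15 h | 15 h | 15 h | 15 h | 15 h |

- ash (time / h: links / %): 0.667: 7; 1.33: 11; 2.50: 24; 5.00: 42; 10.0: 60

(each reading ± 1.5 percentage points)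

- at the start none of second end groups is dissolved
- reactions considered so far: first end groups + second end groups <-> links + by-product; gas <-> second end groups; 2 second end groups -> self-condensation product

1. the flasks put in order of amount of links, in percent of the first end groups charged, best first, at 15 h (autumn / summer / winter / noon / midnight)
2. the amount of links, in percent of the first end groups charged of the flask you put first, at 15 h
3. the amount of links, in percent of the first end groups charged of the flask you put last, at 15 h

One chemist reads the ash run as a decay of first end groups, with 0.11 per hour, and adds a way back. The forecast is hers: “Percent conversion should fall as charge rises, because by-product back-reaction scales with concentration and heavier charges draw down dissolved second end groups”. She gives noon > summer > autumn > winter > midnight, with noon at 78% (68% to 88%) and midnight at 50% (30% to 63%).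

I read the same run as a supply. Up to 2.50 h the ash readings lie on a straight line within their scatter, so I take the slope in molar terms: the feed, the links made per hour while first end groups are plentiful, read as 0.0538 M h⁻¹. Over 15 h that delivers 0.806 M, and this is my crossing charge. Below it the charge can be served; above it dissolving is the rate-limiting step. Midnight stands above it, so I expect 40.3% there, less than her figure. We agree on the order.

The flasks give noon > summer > autumn > winter > midnight, with noon at 82.4% and midnight at 34.9%. Her order and top stand, and her low is 15 percentage points too high; mine is 5.5 points too high. Midnight holds 0.697 M of links, less than the crossing. Noon lies below the crossing, and there her way back has its region: noon stands at 82.0% at 7.50 h and still at 82.4% at 150 h.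

    first end groups + second end groups ⇌ links + by-product (K = 8.80, k = 19.0 M⁻¹ h⁻¹)
    gas ⇌ second end groups, rate k2*(csat - [second end groups]) (kL = 0.510 h⁻¹)
    2 second end groups → self-condensation product (k = 3.20 M⁻¹ h⁻¹)

In midnight at 6.70 h, second end groups have a half-life of 1.4 min by the forward link step alone, much shorter than the dissolving half-time of 1.36 h. Read at 4.0 h, the same midnight flask should by the feed stand at 10.8%; it gives 11.7%.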